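## The problem

Compound 28 is a depsidone. Two benzene rings are joined by a diaryl ether oxygen and by an aryl ester, which together close the seven-membered dioxepinone (ring D), and the second benzene ring carries a fused five-membered 3-hydroxyphthalide (ring C). The atoms of ring A are called a1 (OMe), a2 (H), a3 (CH3), a4 (carbonyl carbon of the ring D ester), a5 (ether oxygen) and a6 (OH); those of ring B are b1 (ether oxygen), b2 (ester oxygen), b3 (CH3), b4 (OH), b5 (lactone carbonyl) and b6 (lactol carbon). Ring A is pentasubstituted and ring B hexasubstituted, and the ether oxygen lies between four ortho substituents, so the a5–O–b1 bond and the substitution patterns of both rings are the constructive problems. The only stereocentre is the lactol carbon on b6, (R) in the target. It is a hemiacetal that can epimerise through the ring-opened formyl carboxylic acid, and no second stereocentre exists to control it, so it has to be set by a catalyst at the end and released without opening the lactol. The ring D aryl ester is cleaved by hydroxide or alkoxide, the lactol is sensitive to base, oxidants and reductants, and the free phenols are electron-rich, so the late steps must be neutral or acidic. The enabling feature is on ring A: the methyl carbon on a3 and the carboxyl carbon on a4 are neighbours and a4 lies beside the a5 aryloxy oxygen. This is the pattern left when a 3-aryloxybenzyne with its triple bond between a3 and a4 takes up a carbon nucleophile at the carbon remote from oxygen and an electrophile at the carbon next to it.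

## Retrosynthesis

**Lactol configuration (28 from 27, 26 and 25).** No skeletal bond is cut; only the acyl–oxygen bond of an acylal is. The (R) centre is fixed as the isobutyrate 26, which cannot ring-open, by acylative dynamic kinetic resolution of the racemic lactol 25. Setting the centre earlier is pointless, because every free lactol on the way would racemise. The forward sequence must remove the benzyl ethers (giving 27) and then the acyl group without base; an enzyme that cleaves the acyl–oxygen bond does the latter.

**Ring C (25 from 23).** The lactol is the ring tautomer of the formyl acid 24. In 23 the acid is a tert-butyl ester and the aldehyde a dimethyl acetal, two groups that one acid treatment removes together and that tolerate organomagnesium reagents. A pseudoester or a phthalide would be shorter to carry but would not survive the key step.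

**Ring D (23 from 22 and 21).** The ester bond between the a4 carbonyl and the b2 oxygen is cut. Closing the ester after the ether is the reliable order for depsidones, because the ether holds acid and phenol together; the reverse order would expose an aryl ester to Grignard reagents. The b2 oxygen therefore needs its own protecting group (PMB in 21), removable in the presence of benzyl ethers, the ester and the acetal.

**Key disconnection (21 from 17).** The a3–CH3 and a4–CO2H bonds are cut together, leading back through the arylmagnesium 20 to the aryne 19 and its precursor 17. Against stepwise cross-coupling and carbonylation this installs both carbons in one flask with the regiochemistry dictated by the a5 aryloxy group. Against starting from an orsellinate-type ring A it allows the three contiguous oxygens a5, a6 and a1 to come from a cheap vanillin-type arene. The precursor 17 carries only heteroatoms on ring A. The forward reaction must tolerate the ester, acetal and benzylic ethers of ring B.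

**Aryne precursor (17 from 16, 15 and 13).** Either placement of iodine and sulfonate on a3 and a4 gives the same aryne 19. Iodine is put on a3 and the sulfonate on a4, because the a4 oxygen can then come from an a4 formyl group by Dakin oxidation (13 to 15), and the resulting phenol has a single free ortho position, a3, so iodination to 16 has no choice. The reverse placement would require iodinating an a3 phenol with two free ortho positions (a2 and a4) of similar electron density, the wanted one being the more hindered. The 4-chlorobenzenesulfonate is chosen for 17 because its ortho-magnesiated form is stable cold and eliminates cleanly on warming.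

**Diaryl ether (13 from 10 and 12).** The a5–O bond is cut. The formyl group of 12 serves twice: it activates the neighbouring C–Br bond for copper-catalysed displacement by the hindered phenoxide of 10, and it later becomes the a4 oxygen. The most congested bond is thus made early, on simple fragments, with all ring B substituents in place.

**Ring A fragment (12 from 11).** Commercial 2-bromoisovanillin 11 already has bromine, hydroxyl and methoxyl in the a5, a6, a1 order next to the formyl group; only O-benzylation is needed.

**Ring B fragment (10 from 9, 8, 6, 5, 4, 3 and 1).** The hexasubstituted ring is built by successive substitution around 2,4-dihydroxy-3-methylbenzoic acid 1, each position being dictated by the groups present: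
- the acid is esterified (3);
- bromine enters the only activated position, the future b1 (4);
- the free para hydroxyl (b2) takes the PMB group (5) and the chelated ortho hydroxyl (b4) the benzyl group (6);
- the last ring hydrogen (b6), flanked by ester and bromine, is magnesiated and formylated (8) and the aldehyde is acetalised (9);
- the bromide is exchanged for hydroxyl (10).

The sequence is linear but uses only substitution reactions with a single possible site.

## Roads not taken

**Alternative 1:** ring A and ring D would be formed together by cutting the a5–a4 and a2–a3 bonds. A 3-aryloxy-2-pyrone bearing a but-2-ynoate on the b2 oxygen (A1) would undergo an intramolecular Diels–Alder reaction on heating, lose CO2 and give the bis-benzyl depsidone methyl pseudoester A2.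
- Merits: the tether enforces the regiochemistry of ring A, the lactol is carried as a robust pseudoester with no organometallic step to survive, and A2 is only a few steps from 28. In steps after the key step this road is better than the chosen one.
- Weak points: the trioxygenated pyrone half of A1 is not an available compound and needs a de novo synthesis with three differentiated oxygens. Its C–O bond to a hexasubstituted phenol has no standard method. The aryl ynoate is an activated ester and a Michael acceptor. The cycloaddition closes a seven-membered tether ring and would need temperatures at which that ester is at risk.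
- Comparison: the chosen plan offers a ring A bought in aromatic form and a key step whose reaction class is established.

**Alternative 2:** ring B would be formed by cutting b1–b6 and b4–b5. The silyloxyfuran A3 and the ynoate A4 would combine by [4+2] addition and opening of the oxygen bridge to give the hexasubstituted phenol A5.
- Merits: all six substituents of ring B arise in one step, the polarity of the two partners matches the required orientation, and the b1 hydroxyl is freed exactly where the ether has to be made. For ring B alone this is clearly shorter than the seven steps used here.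
- Weak points: it solves only ring B and leaves the congested ether and the a3/a4 pattern to other steps. The protecting pattern of A5 would need changing: a b2 benzyl ether is not distinguishable from the other benzyl ethers, and a b4 silyl ether is doubtful in a hot basic ether coupling. The silyloxyfuran is hydrolytically fragile.
- Comparison: the chosen plan offers a ring B sequence in which every step has one possible site and a protecting pattern designed for the aryne step. If the linear sequence proved too long, A5-type chemistry could replace steps 1 to 7 without touching the key step.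

**Alternative 3:** the b6 carbon would be introduced last by cutting the b6–C(=O) bond. The depsidone b5 carboxylic acid A6, with hydrogen on b6, would be palladated under direction of the carboxylate (Pd(OAc)2, Ag2CO3, CO) and carbonylated to the cyclic anhydride A7.
- Merits: ring B needs one substituent fewer during the ether coupling, which would be less hindered, and the formylation and acetalisation steps disappear.
- Weak points: A7 has the b6 carbon at the wrong oxidation level. One of two similar anhydride carbonyls, each flanked by an oxygen substituent, would have to be reduced selectively and only as far as the lactol, in the presence of the ring D ester. The carbonylation itself needs hot oxidising conditions with silver carbonate on the complete, base-sensitive depsidone.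
- Comparison: this road is shorter on paper, but the chosen plan carries the b6 carbon at the aldehyde level from step 5 and so avoids an unsolved regioselective reduction at the end.

Key step: step 13

Assumption: the lactol carbon of 28 epimerises through the ring-opened formyl acid, so the (R)-lactol is taken to be isolable only if it is released last and kept in neutral or weakly acidic media at or below room temperature.

## Route

**Step 1**
Reactants: 1 2,4-dihydroxy-3-methylbenzoic acid
Product: 3 tert-butyl 2,4-dihydroxy-3-methylbenzoate, via acyl imidazolide 2 (not isolated)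
Conditions: CDI, DMF, 40 °C; then tBuOH, DBU, 50 °C
Reagents that add atoms: tert-butanol, CC(C)(C)O
Why: Activation of the acid as its acyl imidazolide and DBU-promoted alcoholysis is an established way to tert-butyl esters of hydroxybenzoic acids; phenols that are transiently carbonylated are regenerated on work-up.

**Step 2**
Reactants: 3 tert-butyl 2,4-dihydroxy-3-methylbenzoate
Product: 4 tert-butyl 5-bromo-2,4-dihydroxy-3-methylbenzoate
Conditions: NBS, MeCN, 0 °C
Reagents that add atoms: N-bromosuccinimide, O=C1CCC(=O)N1Br
Why: Electrophilic aromatic bromination; C5 is ortho to one hydroxyl and para to the other whereas C6 is meta to both, so only the 5-bromide should form.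

**Step 3**
Reactants: 4 tert-butyl 5-bromo-2,4-dihydroxy-3-methylbenzoate
Product: 5 tert-butyl 5-bromo-2-hydroxy-4-[(4-methoxybenzyl)oxy]-3-methylbenzoate
Conditions: PMBCl, K2CO3, DMF, rt
Reagents that add atoms: 4-methoxybenzyl chloride, COc1ccc(CCl)cc1
Why: Williamson etherification; the 2-hydroxyl is hydrogen-bonded to the ester carbonyl, so the more acidic 4-hydroxyl should be alkylated selectively by one equivalent of the chloride.

**Step 4**
Reactants: 5 tert-butyl 5-bromo-2-hydroxy-4-[(4-methoxybenzyl)oxy]-3-methylbenzoate
Product: 6 tert-butyl 2-(benzyloxy)-5-bromo-4-[(4-methoxybenzyl)oxy]-3-methylbenzoate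
Conditions: BnBr, K2CO3, DMF, 60 °C
Reagents that add atoms: benzyl bromide, BrCc1ccccc1
Why: Williamson etherification of the remaining chelated phenol, which needs heat; the tert-butyl ester is inert to carbonate.

**Step 5**
Reactants: 6 tert-butyl 2-(benzyloxy)-5-bromo-4-[(4-methoxybenzyl)oxy]-3-methylbenzoate
Product: 8 tert-butyl 2-(benzyloxy)-5-bromo-6-formyl-4-[(4-methoxybenzyl)oxy]-3-methylbenzoate, via arylmagnesium chloride 7 (not isolated)
Conditions: TMPMgCl·LiCl, THF, −20 to 0 °C; then DMF, 0 °C to rt; aq. NH4Cl
Reagents that add atoms: N,N-dimethylformamide, CN(C)C=O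
Why: Directed ortho-magnesiation with a hindered magnesium amide; the only ring hydrogen lies between the ester and the bromine, which both acidify it, the tert-butyl ester and the aryl bromide tolerate the base at this temperature, and DMF formylates the arylmagnesium.

**Step 6**
Reactants: 8 tert-butyl 2-(benzyloxy)-5-bromo-6-formyl-4-[(4-methoxybenzyl)oxy]-3-methylbenzoate
Product: 9 tert-butyl 2-(benzyloxy)-5-bromo-6-(dimethoxymethyl)-4-[(4-methoxybenzyl)oxy]-3-methylbenzoate
Conditions: HC(OMe)3, MeOH, PPTS (cat.), rt
Reagents that add atoms: trimethyl orthoformate, COC(OC)OC; methanol, CO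
Why: Acid-catalysed acetalisation with the orthoformate as water scavenger; the weak acid at room temperature should leave the tert-butyl ester and the PMB ether intact.

**Step 7**
Reactants: 9 tert-butyl 2-(benzyloxy)-5-bromo-6-(dimethoxymethyl)-4-[(4-methoxybenzyl)oxy]-3-methylbenzoate
Product: 10 tert-butyl 2-(benzyloxy)-6-(dimethoxymethyl)-5-hydroxy-4-[(4-methoxybenzyl)oxy]-3-methylbenzoate
Conditions: Pd2(dba)3 (cat.), tBuXPhos (cat.), KOH, 1,4-dioxane/H2O, 100 °C; then pH 7 phosphate buffer
Reagents that add atoms: potassium hydroxide, [K+].[OH-]
Why: Palladium-catalysed hydroxylation of an aryl bromide (C–O coupling with hydroxide) with a bulky biarylphosphine, which accepts di-ortho-substituted bromides; the hindered tert-butyl ester, the acetal and the benzylic ethers are stable to aqueous hydroxide and the buffered work-up protects the acetal.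

**Step 8**
Reactants: 11 2-bromo-3-hydroxy-4-methoxybenzaldehyde (2-bromoisovanillin)
Product: 12 3-(benzyloxy)-2-bromo-4-methoxybenzaldehyde
Conditions: BnBr, K2CO3, DMF, rt
Reagents that add atoms: benzyl bromide, BrCc1ccccc1
Why: Williamson etherification of a phenol.

**Step 9**
Reactants: 10 tert-butyl 2-(benzyloxy)-6-(dimethoxymethyl)-5-hydroxy-4-[(4-methoxybenzyl)oxy]-3-methylbenzoate; 12 3-(benzyloxy)-2-bromo-4-methoxybenzaldehyde
Product: 13 tert-butyl 2-(benzyloxy)-5-[2-(benzyloxy)-6-formyl-3-methoxyphenoxy]-6-(dimethoxymethyl)-4-[(4-methoxybenzyl)oxy]-3-methylbenzoate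
Conditions: CuI (cat.), picolinic acid (cat.), K3PO4, DMSO, 90 °C
Reagents that add atoms: none
Why: Ullmann diaryl ether coupling; the ortho formyl group activates the C–Br bond towards the copper phenoxide, the picolinic acid ligand is suited to hindered phenols, and all protecting groups are stable to phosphate base.

**Step 10**
Reactants: 13 diaryl ether aldehyde
Product: 15 tert-butyl 2-(benzyloxy)-5-[2-(benzyloxy)-6-hydroxy-3-methoxyphenoxy]-6-(dimethoxymethyl)-4-[(4-methoxybenzyl)oxy]-3-methylbenzoate, via aryl formate 14 (not isolated)
Conditions: mCPBA, Na2HPO4, CH2Cl2, 0 °C to rt; then K2CO3 (cat.), MeOH, 0 °C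
Reagents that add atoms: 3-chloroperbenzoic acid, OOC(=O)c1cccc(Cl)c1
Why: Dakin-type Baeyer–Villiger oxidation; on a ring with para methoxy and ortho aryloxy groups the aryl group migrates in the Criegee intermediate to give the formate, which mild methanolysis cleaves, and the buffer protects the acetal.

**Step 11**
Reactants: 15 phenol with hydroxyl on a4
Product: 16 tert-butyl 2-(benzyloxy)-5-[2-(benzyloxy)-6-hydroxy-5-iodo-3-methoxyphenoxy]-6-(dimethoxymethyl)-4-[(4-methoxybenzyl)oxy]-3-methylbenzoate
Conditions: NIS, MeCN, 0 °C
Reagents that add atoms: N-iodosuccinimide, O=C1CCC(=O)N1I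
Why: Electrophilic iodination of a phenol; the a4 hydroxyl has a single free ortho position, a3, which is also para to the a6 benzyloxy group, while a2 is meta to the hydroxyl, so the iodine should enter at a3.

**Step 12**
Reactants: 16 iodophenol
Product: 17 tert-butyl 2-(benzyloxy)-5-{2-(benzyloxy)-6-[(4-chlorophenyl)sulfonyloxy]-5-iodo-3-methoxyphenoxy}-6-(dimethoxymethyl)-4-[(4-methoxybenzyl)oxy]-3-methylbenzoate
Conditions: 4-ClC6H4SO2Cl, Et3N, DMAP (cat.), CH2Cl2, 0 °C to rt
Reagents that add atoms: 4-chlorobenzenesulfonyl chloride, O=S(=O)(Cl)c1ccc(Cl)cc1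
Why: Sulfonylation of a phenol; the 4-chlorobenzenesulfonate is used because ortho-magnesiated aryl 4-chlorobenzenesulfonates are stable at −78 °C and eliminate cleanly on warming.

**Step 13**
Reactants: 17 iodo sulfonate (iodine on a3, sulfonate on a4)
Product: 21 3-(benzyloxy)-2-{4-(benzyloxy)-5-(tert-butoxycarbonyl)-6-(dimethoxymethyl)-2-[(4-methoxybenzyl)oxy]-3-methylphenoxy}-4-methoxy-6-methylbenzoic acid, via arylmagnesium sulfonate 18 (not isolated), via aryne 19 (not isolated), via methylated arylmagnesium 20 (not isolated)
Conditions: iPrMgCl·LiCl (1.05 equiv), THF, −78 °C; MeMgCl (4 equiv), −78 to 0 °C; CO2 (gas), −40 °C to rt; aq. citric acid, 0 °C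
Reagents that add atoms: methylmagnesium chloride, C[Mg]Cl; carbon dioxide, O=C=O
Why: Iodine–magnesium exchange at −78 °C converts 17 into the arylmagnesium 18, which is stable at this temperature; after excess MeMgCl is added and the mixture is warmed, 18 loses magnesium 4-chlorobenzenesulfonate by β-elimination and gives the a3–a4 aryne 19. MeMgCl adds across the strained triple bond (carbomagnesiation) to give the arylmagnesium 20, and CO2 carboxylates 20 at a4, so the a3–CH3 and a4–CO2H bonds form in one flask. The closest known reaction type is the three-component coupling of 3-alkoxybenzynes, generated from 2-iodoaryl sulfonates by halogen–magnesium exchange, with Grignard reagents and an electrophile. No ring is closed and no stereocentre is formed. The step needs methyl to add at a3: the inductively withdrawing a5 aryloxy group distorts the aryne so that a3 is the more electrophilic carbon and stabilises the developing carbanion on a4, next to oxygen. It also needs chemoselectivity: the exchange is complete before any aryne exists, so only a trace of isopropylmagnesium competes with the large excess of MeMgCl, which should also outrun addition of 18 to 19 and attack of the neighbouring b2 ether oxygen on a4. The tert-butyl ester, flanked by two ortho substituents, and the acetal do not react with Grignard reagents below 0 °C, and the cold citric acid work-up spares the acetal.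

**Step 14**
Reactants: 21 benzoic acid with PMB ether on b2
Product: 22 3-(benzyloxy)-2-[4-(benzyloxy)-5-(tert-butoxycarbonyl)-6-(dimethoxymethyl)-2-hydroxy-3-methylphenoxy]-4-methoxy-6-methylbenzoic acid
Conditions: DDQ, CH2Cl2/pH 7 phosphate buffer, 0 °C to rt
Reagents that add atoms: none
Why: Oxidative cleavage of a PMB ether by DDQ (hydride abstraction from the electron-rich benzylic position, then hydrolysis of the oxocarbenium ion); unsubstituted benzyl ethers react far more slowly and the neutral buffer protects the acetal.

**Step 15**
Reactants: 22 hydroxy acid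
Product: 23 ring D depsidone carrying a6 and b4 benzyl ethers, the b5 tert-butyl ester and the b6 dimethoxymethyl group
Conditions: DCC, DMAP (cat.), CH2Cl2, 0 °C to rt
Reagents that add atoms: none
Why: Steglich-type lactonisation; the diaryl ether holds acid and phenol together, so the seven-membered ring D should close in preference to intermolecular esterification, as is usual for depsidones.

**Step 16**
Reactants: 23 protected depsidone
Product: 25 racemic lactol (3-hydroxyphthalide ring C closed; a6 and b4 benzyl ethers), via formyl acid 24 (not isolated)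
Conditions: TFA, CH2Cl2, H2O, 0 °C to rt
Reagents that add atoms: water, O
Why: Acidolysis of the tert-butyl ester and hydrolysis of the acetal give the 2-formylbenzoic acid 24, which exists as its ring tautomer, the 3-hydroxyphthalide; the lactol forms as the racemate, and the benzyl ethers and the ring D ester are stable to TFA at this temperature.

**Step 17**
Reactants: 25 racemic lactol
Product: 26 (R)-isobutyrate of the lactol (a6 and b4 benzyl ethers)
Conditions: benzotetramisole (10 mol %; the antipode that furnishes the (R)-ester), (iPrCO)2O, iPr2NEt, CHCl3, 0 °C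
Reagents that add atoms: isobutyric anhydride, CC(C)C(=O)OC(=O)C(C)C
Why: Acylative dynamic kinetic resolution of a 3-hydroxyphthalide; the amine base interconverts the lactol enantiomers through the ring-opened formyl carboxylate while the chiral acyl isothiouronium ion acylates one of them faster, so the new stereocentre is set by the catalyst alone. The catalyst has to acylate the (R)-lactol preferentially; the sense must be checked on the first run.

**Step 18**
Reactants: 26 (R)-isobutyrate bis-benzyl ether
Product: 27 (R)-isobutyrate of the lactol with free a6 and b4 hydroxyls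
Conditions: H2 (1 atm), Pd/C, EtOAc, rt
Reagents that add atoms: none
Why: Hydrogenolysis of aryl benzyl ethers under neutral conditions; the stereocentre is an acylal and cannot epimerise, and the reaction is stopped as soon as both ethers are cleaved to spare the benzylic acyloxy group.

**Step 19**
Reactants: 27 (R)-isobutyrate diphenol
Product: 28 target depsidone CNP0211607.1 with the (R)-lactol
Conditions: immobilised Candida antarctica lipase B, phosphate buffer pH 6/MTBE, 10 °C
Reagents that add atoms: none
Why: Lipase-catalysed hydrolysis of a phthalidyl ester; the serine hydrolase cleaves the acyl–oxygen bond and leaves the C–O bond at the stereocentre untouched, so the (R) configuration is retained, and weakly acidic pH at low temperature slows ring opening of the liberated lactol.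

## Compound list

1 | 2,4-dihydroxy-3-methylbenzoic acid | Cc1c(O)ccc(C(=O)O)c1O | starting material
2 | (2,4-dihydroxy-3-methylphenyl)(imidazol-1-yl)methanone (acyl imidazolide) | Cc1c(O)ccc(C(=O)n2ccnc2)c1O | intermediate
3 | tert-butyl 2,4-dihydroxy-3-methylbenzoate | Cc1c(O)ccc(C(=O)OC(C)(C)C)c1O | intermediate
4 | tert-butyl 5-bromo-2,4-dihydroxy-3-methylbenzoate | Cc1c(O)c(Br)cc(C(=O)OC(C)(C)C)c1O | intermediate
5 | tert-butyl 5-bromo-2-hydroxy-4-[(4-methoxybenzyl)oxy]-3-methylbenzoate | Cc1c(OCc2ccc(OC)cc2)c(Br)cc(C(=O)OC(C)(C)C)c1O | intermediate
6 | tert-butyl 2-(benzyloxy)-5-bromo-4-[(4-methoxybenzyl)oxy]-3-methylbenzoate | Cc1c(OCc2ccc(OC)cc2)c(Br)cc(C(=O)OC(C)(C)C)c1OCc1ccccc1 | intermediate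
7 | 6-(chloromagnesio) derivative of 6 (arylmagnesium chloride between ester and bromine) | Cc1c(OCc2ccc(OC)cc2)c(Br)c([Mg]Cl)c(C(=O)OC(C)(C)C)c1OCc1ccccc1 | intermediate
8 | tert-butyl 2-(benzyloxy)-5-bromo-6-formyl-4-[(4-methoxybenzyl)oxy]-3-methylbenzoate | Cc1c(OCc2ccc(OC)cc2)c(Br)c(C=O)c(C(=O)OC(C)(C)C)c1OCc1ccccc1 | intermediate
9 | tert-butyl 2-(benzyloxy)-5-bromo-6-(dimethoxymethyl)-4-[(4-methoxybenzyl)oxy]-3-methylbenzoate | Cc1c(OCc2ccc(OC)cc2)c(Br)c(C(OC)OC)c(C(=O)OC(C)(C)C)c1OCc1ccccc1 | intermediate
10 | tert-butyl 2-(benzyloxy)-6-(dimethoxymethyl)-5-hydroxy-4-[(4-methoxybenzyl)oxy]-3-methylbenzoate | Cc1c(OCc2ccc(OC)cc2)c(O)c(C(OC)OC)c(C(=O)OC(C)(C)C)c1OCc1ccccc1 | intermediate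
11 | 2-bromo-3-hydroxy-4-methoxybenzaldehyde | COc1ccc(C=O)c(Br)c1O | starting material
12 | 3-(benzyloxy)-2-bromo-4-methoxybenzaldehyde | COc1ccc(C=O)c(Br)c1OCc1ccccc1 | intermediate
13 | tert-butyl 2-(benzyloxy)-5-[2-(benzyloxy)-6-formyl-3-methoxyphenoxy]-6-(dimethoxymethyl)-4-[(4-methoxybenzyl)oxy]-3-methylbenzoate | COc1ccc(C=O)c(Oc2c(OCc3ccc(OC)cc3)c(C)c(OCc3ccccc3)c(C(=O)OC(C)(C)C)c2C(OC)OC)c1OCc1ccccc1 | intermediate
14 | tert-butyl 2-(benzyloxy)-5-[2-(benzyloxy)-6-(formyloxy)-3-methoxyphenoxy]-6-(dimethoxymethyl)-4-[(4-methoxybenzyl)oxy]-3-methylbenzoate | COc1ccc(OC=O)c(Oc2c(OCc3ccc(OC)cc3)c(C)c(OCc3ccccc3)c(C(=O)OC(C)(C)C)c2C(OC)OC)c1OCc1ccccc1 | intermediate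
15 | tert-butyl 2-(benzyloxy)-5-[2-(benzyloxy)-6-hydroxy-3-methoxyphenoxy]-6-(dimethoxymethyl)-4-[(4-methoxybenzyl)oxy]-3-methylbenzoate | COc1ccc(O)c(Oc2c(OCc3ccc(OC)cc3)c(C)c(OCc3ccccc3)c(C(=O)OC(C)(C)C)c2C(OC)OC)c1OCc1ccccc1 | intermediate
16 | tert-butyl 2-(benzyloxy)-5-[2-(benzyloxy)-6-hydroxy-5-iodo-3-methoxyphenoxy]-6-(dimethoxymethyl)-4-[(4-methoxybenzyl)oxy]-3-methylbenzoate | COc1cc(I)c(O)c(Oc2c(OCc3ccc(OC)cc3)c(C)c(OCc3ccccc3)c(C(=O)OC(C)(C)C)c2C(OC)OC)c1OCc1ccccc1 | intermediate
17 | tert-butyl 2-(benzyloxy)-5-{2-(benzyloxy)-6-[(4-chlorophenyl)sulfonyloxy]-5-iodo-3-methoxyphenoxy}-6-(dimethoxymethyl)-4-[(4-methoxybenzyl)oxy]-3-methylbenzoate | COc1cc(I)c(OS(=O)(=O)c2ccc(Cl)cc2)c(Oc2c(OCc3ccc(OC)cc3)c(C)c(OCc3ccccc3)c(C(=O)OC(C)(C)C)c2C(OC)OC)c1OCc1ccccc1 | intermediate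
18 | arylmagnesium chloride from 17 (MgCl on a3 in place of iodine, sulfonate on a4) | COc1cc([Mg]Cl)c(OS(=O)(=O)c2ccc(Cl)cc2)c(Oc2c(OCc3ccc(OC)cc3)c(C)c(OCc3ccccc3)c(C(=O)OC(C)(C)C)c2C(OC)OC)c1OCc1ccccc1 | intermediate
19 | aryne with the triple bond between a3 and a4 (a1 OMe, a5 aryloxy, a6 OBn) | COC1=CC#CC(Oc2c(OCc3ccc(OC)cc3)c(C)c(OCc3ccccc3)c(C(=O)OC(C)(C)C)c2C(OC)OC)=C1OCc1ccccc1 | intermediate
20 | arylmagnesium chloride with methyl on a3 and MgCl on a4 | COc1cc(C)c([Mg]Cl)c(Oc2c(OCc3ccc(OC)cc3)c(C)c(OCc3ccccc3)c(C(=O)OC(C)(C)C)c2C(OC)OC)c1OCc1ccccc1 | intermediate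
21 | 3-(benzyloxy)-2-{4-(benzyloxy)-5-(tert-butoxycarbonyl)-6-(dimethoxymethyl)-2-[(4-methoxybenzyl)oxy]-3-methylphenoxy}-4-methoxy-6-methylbenzoic acid | COc1cc(C)c(C(=O)O)c(Oc2c(OCc3ccc(OC)cc3)c(C)c(OCc3ccccc3)c(C(=O)OC(C)(C)C)c2C(OC)OC)c1OCc1ccccc1 | intermediate
22 | 3-(benzyloxy)-2-[4-(benzyloxy)-5-(tert-butoxycarbonyl)-6-(dimethoxymethyl)-2-hydroxy-3-methylphenoxy]-4-methoxy-6-methylbenzoic acid | COc1cc(C)c(C(=O)O)c(Oc2c(O)c(C)c(OCc3ccccc3)c(C(=O)OC(C)(C)C)c2C(OC)OC)c1OCc1ccccc1 | intermediate
23 | depsidone with ring D closed (a4 carbonyl to b2 oxygen); a6 and b4 benzyl ethers; b5 tert-butyl ester; b6 dimethoxymethyl group | COc1cc(C)c2c(c1OCc1ccccc1)Oc1c(c(C)c(OCc3ccccc3)c(C(=O)OC(C)(C)C)c1C(OC)OC)OC2=O | intermediate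
24 | depsidone with b5 carboxylic acid and b6 formyl group (open form of the lactol); a6 and b4 benzyl ethers | COc1cc(C)c2c(c1OCc1ccccc1)Oc1c(c(C)c(OCc3ccccc3)c(C(=O)O)c1C=O)OC2=O | intermediate
25 | racemic lactol: depsidone with the 3-hydroxyphthalide ring C; a6 and b4 benzyl ethers | COc1cc(C)c2c(c1OCc1ccccc1)Oc1c(c(C)c(OCc3ccccc3)c3c1C(O)OC3=O)OC2=O | intermediate
26 | (R)-isobutyrate of lactol 25 (acyloxy group on the b6 lactol carbon); a6 and b4 benzyl ethers | COc1cc(C)c2c(c1OCc1ccccc1)Oc1c(c(C)c(OCc3ccccc3)c3c1[C@H](OC(=O)C(C)C)OC3=O)OC2=O | intermediate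
27 | (R)-isobutyrate of the lactol with free a6 and b4 hydroxyls | COc1cc(C)c2c(c1O)Oc1c(c(C)c(O)c3c1[C@H](OC(=O)C(C)C)OC3=O)OC2=O | intermediate
28 | CNP0211607.1: depsidone with a1 OMe, a3 CH3, a6 OH, b3 CH3, b4 OH and the (R)-3-hydroxyphthalide ring C on b5/b6 | COc1cc(C)c2c(c1O)Oc1c(c(C)c(O)c3c1[C@H](O)OC3=O)OC2=O | target

## Step count and uncertain steps

Total: 19 steps. Longest linear sequence: 18 steps (steps 1 to 7 and 9 to 19, from 1); ring A contributes one further step (step 8).

**Step 13 (key step).** Most likely failure: methyl transfer to the aryne 19 is too slow, so that addition of the arylmagnesium 18 to 19, capture of the aryne by the neighbouring b2 ether oxygen, or sulfonyl transfer to the Grignard reagent take over; a minor loss could come from incomplete regiocontrol of the methyl addition. Fallback, from 16 and back at 21: Suzuki–Miyaura methylation of the aryl iodide (MeB(OH)2, Pd(dppf)Cl2, K2CO3, dioxane/H2O) gives the a3-methyl phenol F1. Triflation (Tf2O, pyridine) gives the aryl triflate F2. Palladium-catalysed hydroxycarbonylation (Pd(OAc)2, dppf, CO, KOAc, DMSO) converts F2 into the acid 21. The two carbons are then introduced one at a time by cross-coupling and no aryne is involved.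

**Step 9.** Most likely failure: slow C–O bond formation because both partners carry two ortho substituents, with reductive loss of bromine from 12 taking over. Fallback, from 10 and back at 13: nucleophilic aromatic substitution without copper on the fluoro analogue 3-(benzyloxy)-2-fluoro-4-methoxybenzaldehyde F3 (from commercial 2-fluoro-3-hydroxy-4-methoxybenzaldehyde, BnBr, K2CO3). Phenol 10 and F3 with Cs2CO3 in DMSO at 110 °C should give 13 through a Meisenheimer adduct stabilised by the ortho formyl group.

**Step 17.** Most likely failure: low enantioselectivity or slow acylation, because the lactol carbon is shielded by the ortho aryloxy group and uncatalysed acylation of the lactol alkoxide competes. Fallback, from 25 and back at 26: acylation without a chiral catalyst (isobutyric anhydride, DMAP, Et3N) gives the racemic isobutyrate F4, which is configurationally stable and is separated on a chiral stationary phase into 26 and its enantiomer F5. F5 is returned to racemic 25 by lipase hydrolysis and recycled.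

**Step 18.** Most likely failure: hydrogenolysis of the benzylic acyloxy C–O bond of the phthalide competing with cleavage of the benzyl ethers. Fallback, from 25 and back at 28: the benzyl ethers are removed first (H2, Pd/C, EtOAc) to give the racemic triol lactol F6. Acylative dynamic kinetic resolution with excess isobutyric anhydride and benzotetramisole of the required handedness gives the (R)-tris(isobutyrate) F7. The lipase of step 19 then removes all three acyl groups to give 28.

**Step 19.** Most likely failure: partial racemisation of the liberated lactol during the aqueous hydrolysis, or slow turnover of a hindered ester by the enzyme. Fallback, from 25 and back at 28: the dynamic kinetic resolution of step 17 is run with 4-azidobutanoic anhydride to give the (R)-4-azidobutanoate F8. Hydrogenation (H2, Pd/C, EtOAc) cleaves the benzyl ethers and reduces the azide to the amine F9, which cyclises to 2-pyrrolidinone and releases 28 without water or enzyme.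

## Further compounds

F1 | step 13 | tert-butyl 2-(benzyloxy)-5-[2-(benzyloxy)-6-hydroxy-3-methoxy-5-methylphenoxy]-6-(dimethoxymethyl)-4-[(4-methoxybenzyl)oxy]-3-methylbenzoate | COc1cc(C)c(O)c(Oc2c(OCc3ccc(OC)cc3)c(C)c(OCc3ccccc3)c(C(=O)OC(C)(C)C)c2C(OC)OC)c1OCc1ccccc1
F2 | step 13 | aryl triflate of F1 (trifluoromethanesulfonyloxy group on a4) | COc1cc(C)c(OS(=O)(=O)C(F)(F)F)c(Oc2c(OCc3ccc(OC)cc3)c(C)c(OCc3ccccc3)c(C(=O)OC(C)(C)C)c2C(OC)OC)c1OCc1ccccc1
F3 | step 9 | 3-(benzyloxy)-2-fluoro-4-methoxybenzaldehyde | COc1ccc(C=O)c(F)c1OCc1ccccc1
F4 | step 17 | racemic isobutyrate of lactol 25 | COc1cc(C)c2c(c1OCc1ccccc1)Oc1c(c(C)c(OCc3ccccc3)c3c1C(OC(=O)C(C)C)OC3=O)OC2=O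
F5 | step 17 | (S)-isobutyrate, enantiomer of 26 | COc1cc(C)c2c(c1OCc1ccccc1)Oc1c(c(C)c(OCc3ccccc3)c3c1[C@@H](OC(=O)C(C)C)OC3=O)OC2=O
F6 | step 18 | racemic lactol with free a6 and b4 hydroxyls (racemic 28) | COc1cc(C)c2c(c1O)Oc1c(c(C)c(O)c3c1C(O)OC3=O)OC2=O
F7 | step 18 | (R)-tris(isobutyrate): isobutyryl groups on the a6 oxygen, the b4 oxygen and the lactol oxygen | COc1cc(C)c2c(c1OC(=O)C(C)C)Oc1c(c(C)c(OC(=O)C(C)C)c3c1[C@H](OC(=O)C(C)C)OC3=O)OC2=O
F8 | step 19 | (R)-4-azidobutanoate of lactol 25; a6 and b4 benzyl ethers | COc1cc(C)c2c(c1OCc1ccccc1)Oc1c(c(C)c(OCc3ccccc3)c3c1[C@H](OC(=O)CCCN=[N+]=[N-])OC3=O)OC2=O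
F9 | step 19 | (R)-4-aminobutanoate of the lactol with free a6 and b4 hydroxyls | COc1cc(C)c2c(c1O)Oc1c(c(C)c(O)c3c1[C@H](OC(=O)CCCN)OC3=O)OC2=O
A1 | alternative 1 | 4-(benzyloxy)-5-methoxy-2-pyrone bearing on C3 the ring B aryloxy group with the b2 but-2-ynoate, the b4 benzyl ether and the methyl pseudoester | O=C1OC=C(OC)C(OCc2ccccc2)=C1Oc1c(OC(=O)C#CC)c(C)c(OCc2ccccc2)c2c1C(OC)OC2=O
A2 | alternative 1 | bis-benzyl depsidone methyl pseudoester (racemic at the acetal carbon) | COc1cc(C)c2c(c1OCc1ccccc1)Oc1c(c(C)c(OCc3ccccc3)c3c1C(OC)OC3=O)OC2=O
A3 | alternative 2 | 4-(benzyloxy)-2-(tert-butyldimethylsilyloxy)-3-methylfuran | CC1=C(O[Si](C)(C)C(C)(C)C)OC=C1OCc1ccccc1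
A4 | alternative 2 | tert-butyl 4,4-diethoxybut-2-ynoate | CCOC(OCC)C#CC(=O)OC(C)(C)C
A5 | alternative 2 | tert-butyl 4-(benzyloxy)-2-(diethoxymethyl)-3-hydroxy-5-methyl-6-(tert-butyldimethylsilyloxy)benzoate | CC(C)(C)OC(=O)c1c(O[Si](C)(C)C(C)(C)C)c(C)c(OCc2ccccc2)c(O)c1C(OCC)OCC
A6 | alternative 3 | bis-benzyl depsidone b5-carboxylic acid with hydrogen on b6 | COc1cc(C)c2c(c1OCc1ccccc1)Oc1cc(C(=O)O)c(OCc3ccccc3)c(C)c1OC2=O
A7 | alternative 3 | bis-benzyl depsidone b5,b6-dicarboxylic anhydride | COc1cc(C)c2c(c1OCc1ccccc1)Oc1c3C(=O)OC(=O)c3c(OCc3ccccc3)c(C)c1OC2=O
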